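**Plan**

1. Retrosynthesis: after the phenol is unmasked (O–benzyl), the target is cut at the bond between the benzylic CH2 on C3 of the lactone and the ipso carbon of the 3-hydroxy-4-methoxyphenyl ring. Further cuts are C3–CH2 (enolate alkylation), the lactone O1–C2 bond (lactonisation) and the two C–H bonds of a Stobbe alkene.
2. Enabling feature: this benzylic carbon is exocyclic on C3, the only enolisable ring carbon (alpha to the lactone C2=O). It can therefore be brought in as a carboxymethyl group anti to the C4 substituent. The carboxyl then acts as a traceless radical handle: CO2 is extruded and the primary radical is joined on nickel to an aryl iodide, so both carbons come from electrophiles.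
3. Forward order: Stobbe condensation, asymmetric hydrogenation, ester reduction/lactonisation (the only ring closure, the γ-lactone), trans alkylation with a bromoacetate, acidolysis, decarboxylative arylation, debenzylation.
4. Stereochemistry: C4 (R) comes from catalyst-controlled hydrogenation. C3 (R) comes from substrate-controlled alkylation anti to the C4 veratryl group (trans is also the thermodynamic isomer). The key step forms a radical only on the exocyclic carbon and leaves both centres untouched.

Key step: step 7

Remark: 5-iodo-2-methoxyphenol (11) is taken as a catalogue compound; the iodide is preferred to the bromide so that oxidative addition to Ni(0) keeps pace with reduction of the redox-active ester.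

**Step 1**
Reactants: 1 3,4-dimethoxybenzaldehyde; 2 dimethyl succinate
Product: 3 (E)-4-(3,4-dimethoxyphenyl)-3-(methoxycarbonyl)but-3-enoic acid
Conditions: NaOMe (2.2 equiv), MeOH, reflux; then aq. HCl
Reagents that add atoms: none
Why: Stobbe condensation of a non-enolisable aryl aldehyde with the succinate enolate should stop at the half-ester whose free acid is the CH2CO2H arm, mainly as the E alkene, and either alkene geometry is acceptable for step 2.

**Step 2**
Reactants: 3 (E)-4-(3,4-dimethoxyphenyl)-3-(methoxycarbonyl)but-3-enoic acid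
Product: 4 (R)-4-(3,4-dimethoxyphenyl)-3-(methoxycarbonyl)butanoic acid
Conditions: H2 (5 bar), [Rh(cod)((S,S)-Et-DuPhos)]BF4 (0.5 mol%), NaOMe (10 mol%), MeOH, rt
Reagents that add atoms: none
Why: Rh-bisphospholane asymmetric hydrogenation of a Stobbe-type itaconate half-ester, in which the carboxylate arm chelates rhodium as the acylamino group of an enamide does, should set the future C4 centre as R under catalyst control; the (S,S) ligand is the antipode expected to give R by that analogy, and the sense would be checked on lactone 6 before going on.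

**Step 3**
Reactants: 4 (R)-4-(3,4-dimethoxyphenyl)-3-(methoxycarbonyl)butanoic acid
Product: 6 (R)-4-(3,4-dimethoxybenzyl)dihydrofuran-2(3H)-one, via hydroxy acid 5 (not isolated)
Conditions: KOH (1.0 equiv), EtOH, 0 °C; CaCl2, NaBH4, EtOH, −10 °C to rt; then 3 M HCl, rt
Reagents that add atoms: none
Why: Chemoselective borohydride reduction, in which calcium borohydride should reduce the methyl ester but not the potassium carboxylate, followed by acid-promoted lactonisation of the γ-hydroxy acid; the stereocentre is no longer alpha to a carbonyl once the ester is reduced, so it should be carried through unchanged.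

**Step 4**
Reactants: 6 (R)-4-(3,4-dimethoxybenzyl)dihydrofuran-2(3H)-one; 7 tert-butyl bromoacetate
Product: 9 tert-butyl 2-[(3R,4R)-4-(3,4-dimethoxybenzyl)-2-oxotetrahydrofuran-3-yl]acetate, via lithium enolate 8 (not isolated)
Conditions: LiHMDS (1.1 equiv), THF, −78 °C; then 7 (1.3 equiv), −78 to −40 °C
Reagents that add atoms: none
Why: Enolate alkylation of a β-substituted γ-butyrolactone, in which the electrophile should approach the planar enolate anti to the C4 veratryl group and so set C3 as R (trans), the same facial preference that governs benzylation of this lactone class.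

**Step 5**
Reactants: 9 tert-butyl 2-[(3R,4R)-4-(3,4-dimethoxybenzyl)-2-oxotetrahydrofuran-3-yl]acetate
Product: 10 2-[(3R,4R)-4-(3,4-dimethoxybenzyl)-2-oxotetrahydrofuran-3-yl]acetic acid
Conditions: TFA/CH2Cl2 (1:4), 0 °C to rt
Reagents that add atoms: none
Why: Acidolysis of the tert-butyl ester (alkyl–oxygen cleavage) should free the acid without base, so the lactone, the aryl methyl ethers and both stereocentres should be unaffected.

**Step 6**
Reactants: 11 5-iodo-2-methoxyphenol
Product: 12 2-(benzyloxy)-4-iodo-1-methoxybenzene
Conditions: BnBr (1.1 equiv), K2CO3, DMF, rt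
Reagents that add atoms: benzyl bromide, BrCc1ccccc1
Why: Williamson etherification masks the phenol, which could otherwise be acylated by the active ester or bind nickel as phenoxide in step 7, with a group that leaves by neutral hydrogenolysis.

**Step 7**
Reactants: 10 2-[(3R,4R)-4-(3,4-dimethoxybenzyl)-2-oxotetrahydrofuran-3-yl]acetic acid; 12 2-(benzyloxy)-4-iodo-1-methoxybenzene
Product: 14 (3R,4R)-3-[3-(benzyloxy)-4-methoxybenzyl]-4-(3,4-dimethoxybenzyl)dihydrofuran-2(3H)-one, via N-acyloxyphthalimide ester 13 (not isolated)
Conditions: NHPI (1.1 equiv), DIC (1.1 equiv), DMAP (5 mol%), CH2Cl2, rt; filter, evaporate; then 12 (1.5 equiv), NiBr2·dme (10 mol%), dtbbpy (10 mol%), Zn (2 equiv), DMA, rt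
Reagents that add atoms: N-hydroxyphthalimide, O=C1c2ccccc2C(=O)N1O (its atoms are carried only in 13 and leave again as phthalimide)
Why: Zinc reduces Ni(II) to Ni(0), which inserts into the C–I bond of 12, while one-electron reduction of ester 13 by low-valent nickel or zinc expels phthalimide anion and CO2 and leaves a primary radical on the exocyclic carbon of C3; the arylnickel(II) species captures this radical and C(sp3)–C(sp2) reductive elimination from Ni(III) should give 14. The closest known reaction type is the nickel-catalysed decarboxylative cross-electrophile coupling of N-hydroxyphthalimide esters of primary aliphatic acids with aryl iodides. No ring is closed and no stereocentre is created; C3 and C4 should be retained because the radical sits on the exocyclic carbon and the medium is not basic. The step needs cross-coupling to win over biaryl formation, alkyl dimerisation and hydrodecarboxylation, which the different activation modes of the partners (two-electron oxidative addition for the iodide, one-electron reduction for the ester) and an excess of 12 should secure. In the substrate the radical has no 1,5-hydrogen to translocate and no β-leaving group, 3-exo attack on the lactone carbonyl (1,2-acyl shift) is slow for an ester, and β-hydride loss from the alkylnickel toward an α-methylene lactone should be outrun by reductive elimination.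

**Step 8**
Reactants: 14 (3R,4R)-3-[3-(benzyloxy)-4-methoxybenzyl]-4-(3,4-dimethoxybenzyl)dihydrofuran-2(3H)-one
Product: 15 Prestegane A, (3R,4R)-4-(3,4-dimethoxybenzyl)-3-(3-hydroxy-4-methoxybenzyl)dihydrofuran-2(3H)-one
Conditions: H2 (1 atm), 10% Pd/C, EtOAc/EtOH, rt
Reagents that add atoms: none
Why: Hydrogenolysis of the aryl benzyl ether under neutral conditions should free the phenol without touching the lactone, the methyl ethers or the epimerisable C3 centre.

**Compound list**

1 | 3,4-dimethoxybenzaldehyde | COc1ccc(C=O)cc1OC | starting material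
2 | dimethyl succinate | COC(=O)CCC(=O)OC | starting material
3 | (E)-4-(3,4-dimethoxyphenyl)-3-(methoxycarbonyl)but-3-enoic acid | COC(=O)/C(CC(=O)O)=C/c1ccc(OC)c(OC)c1 | intermediate
4 | (R)-4-(3,4-dimethoxyphenyl)-3-(methoxycarbonyl)butanoic acid | COC(=O)[C@@H](CC(=O)O)Cc1ccc(OC)c(OC)c1 | intermediate
5 | (R)-4-(3,4-dimethoxyphenyl)-3-(hydroxymethyl)butanoic acid (present as its carboxylate) | OC[C@@H](CC(=O)O)Cc1ccc(OC)c(OC)c1 | intermediate (not isolated)
6 | (R)-4-(3,4-dimethoxybenzyl)dihydrofuran-2(3H)-one | O=C1OC[C@H](Cc2ccc(OC)c(OC)c2)C1 | intermediate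
7 | tert-butyl bromoacetate | CC(C)(C)OC(=O)CBr | starting material
8 | lithium enolate of 6 | [Li]OC1=C[C@@H](Cc2ccc(OC)c(OC)c2)CO1 | intermediate (not isolated)
9 | tert-butyl 2-[(3R,4R)-4-(3,4-dimethoxybenzyl)-2-oxotetrahydrofuran-3-yl]acetate | CC(C)(C)OC(=O)C[C@H]1C(=O)OC[C@@H]1Cc1ccc(OC)c(OC)c1 | intermediate
10 | 2-[(3R,4R)-4-(3,4-dimethoxybenzyl)-2-oxotetrahydrofuran-3-yl]acetic acid | OC(=O)C[C@H]1C(=O)OC[C@@H]1Cc1ccc(OC)c(OC)c1 | intermediate
11 | 5-iodo-2-methoxyphenol | COc1ccc(I)cc1O | starting material
12 | 2-(benzyloxy)-4-iodo-1-methoxybenzene | COc1ccc(I)cc1OCc1ccccc1 | intermediate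
13 | 1,3-dioxoisoindolin-2-yl 2-[(3R,4R)-4-(3,4-dimethoxybenzyl)-2-oxotetrahydrofuran-3-yl]acetate | O=C(C[C@H]1C(=O)OC[C@@H]1Cc1ccc(OC)c(OC)c1)ON1C(=O)c2ccccc2C1=O | intermediate (not isolated)
14 | (3R,4R)-3-[3-(benzyloxy)-4-methoxybenzyl]-4-(3,4-dimethoxybenzyl)dihydrofuran-2(3H)-one | COc1ccc(C[C@H]2C(=O)OC[C@@H]2Cc2ccc(OC)c(OC)c2)cc1OCc1ccccc1 | intermediate
15 | Prestegane A, (3R,4R)-4-(3,4-dimethoxybenzyl)-3-(3-hydroxy-4-methoxybenzyl)dihydrofuran-2(3H)-one | COc1ccc(C[C@H]2C(=O)OC[C@@H]2Cc2ccc(OC)c(OC)c2)cc1O | target

**Count**

Total steps: 8. Longest linear sequence: 7 (steps 1–5, 7, 8); step 6 is a one-step branch.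

**Steps most likely to fail**

Step 7. Radical generation from the active ester may fall out of step with formation of the arylnickel species, which would divert material to hydrodecarboxylation, alkyl dimerisation or biaryl formation; β-hydride loss from the alkylnickel is a further drain. The fallback forms the same CH2–aryl bond by polar conjugate addition; it sets out from lactone 6 and returns at 14. Enolate 8 is treated with dimethylmethylideneammonium iodide to give (3S,4R)-3-[(dimethylamino)methyl]-4-(3,4-dimethoxybenzyl)dihydrofuran-2(3H)-one F1. Methylation with MeI gives the trimethylammonium iodide F2, and aqueous NaHCO3 eliminates trimethylamine to give (4R)-4-(3,4-dimethoxybenzyl)-3-methylenedihydrofuran-2(3H)-one F3. Rhodium-catalysed 1,4-addition of purchased 3-(benzyloxy)-4-methoxyphenylboronic acid ([Rh(cod)OH]2, dioxane/water, 50 °C) should place the aryl group on the exocyclic carbon. Protonation anti to the C4 group is expected to favour the cis epimer (3S,4R)-3-[3-(benzyloxy)-4-methoxybenzyl]-4-(3,4-dimethoxybenzyl)dihydrofuran-2(3H)-one F4 beside 14. DBU in warm toluene should then equilibrate C3 toward the more stable trans lactone 14, with residual F4 separated and recycled.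

Step 4. Proton exchange between enolate 8 and the product may lead to double alkylation, the enolate may attack the ester carbonyl of 7, and trans selectivity may be incomplete. The fallback avoids an ester-bearing electrophile and also bypasses 9 and step 5; it sets out from 6 and returns at 10. Enolate 8 is alkylated with allyl bromide to give (3R,4R)-3-allyl-4-(3,4-dimethoxybenzyl)dihydrofuran-2(3H)-one F5. One-pot dihydroxylation and periodate cleavage (cat. OsO4, NaIO4, 2,6-lutidine, dioxane/water) passes through the 2,3-dihydroxypropyl lactone F6 to 2-[(3R,4R)-4-(3,4-dimethoxybenzyl)-2-oxotetrahydrofuran-3-yl]acetaldehyde F7. Pinnick oxidation (NaClO2, NaH2PO4, 2-methyl-2-butene) then gives acid 10.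

Step 2. Facial discrimination by the catalyst may be insufficient for this alkene (E/Z mixture, carboxylate binding), or the sense of induction may be opposite to that expected. The fallback replaces catalyst control by a stoichiometric auxiliary; it sets out from bromoacetate 7 and returns at 6. Purchased 3-(3,4-dimethoxyphenyl)propanoic acid is attached to (S)-4-benzyl-2-oxazolidinone (PivCl, Et3N, LiCl, THF) to give (S)-4-benzyl-3-[3-(3,4-dimethoxyphenyl)propanoyl]oxazolidin-2-one F8. Treatment with NaHMDS at −78 °C and then 7 should give, by attack anti to the auxiliary benzyl group, tert-butyl (R)-4-[(S)-4-benzyl-2-oxooxazolidin-3-yl]-3-(3,4-dimethoxybenzyl)-4-oxobutanoate F9. LiBH4 removes the auxiliary reductively to give tert-butyl (R)-4-(3,4-dimethoxyphenyl)-3-(hydroxymethyl)butanoate F10, and TFA closes the lactone to 6.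

**Further compounds**

F1 | step 7 | (3S,4R)-3-[(dimethylamino)methyl]-4-(3,4-dimethoxybenzyl)dihydrofuran-2(3H)-one | CN(C)C[C@H]1C(=O)OC[C@@H]1Cc1ccc(OC)c(OC)c1
F2 | step 7 | {[(3S,4R)-4-(3,4-dimethoxybenzyl)-2-oxotetrahydrofuran-3-yl]methyl}trimethylammonium iodide | C[N+](C)(C)C[C@H]1C(=O)OC[C@@H]1Cc1ccc(OC)c(OC)c1.[I-]
F3 | step 7 | (4R)-4-(3,4-dimethoxybenzyl)-3-methylenedihydrofuran-2(3H)-one | C=C1C(=O)OC[C@@H]1Cc1ccc(OC)c(OC)c1
F4 | step 7 | (3S,4R)-3-[3-(benzyloxy)-4-methoxybenzyl]-4-(3,4-dimethoxybenzyl)dihydrofuran-2(3H)-one | COc1ccc(C[C@@H]2C(=O)OC[C@@H]2Cc2ccc(OC)c(OC)c2)cc1OCc1ccccc1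
F5 | step 4 | (3R,4R)-3-allyl-4-(3,4-dimethoxybenzyl)dihydrofuran-2(3H)-one | C=CC[C@H]1C(=O)OC[C@@H]1Cc1ccc(OC)c(OC)c1
F6 | step 4 | (3R,4R)-3-(2,3-dihydroxypropyl)-4-(3,4-dimethoxybenzyl)dihydrofuran-2(3H)-one (both carbinol epimers) | OCC(O)C[C@H]1C(=O)OC[C@@H]1Cc1ccc(OC)c(OC)c1
F7 | step 4 | 2-[(3R,4R)-4-(3,4-dimethoxybenzyl)-2-oxotetrahydrofuran-3-yl]acetaldehyde | O=CC[C@H]1C(=O)OC[C@@H]1Cc1ccc(OC)c(OC)c1
F8 | step 2 | (S)-4-benzyl-3-[3-(3,4-dimethoxyphenyl)propanoyl]oxazolidin-2-one | COc1ccc(CCC(=O)N2[C@@H](Cc3ccccc3)COC2=O)cc1OC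
F9 | step 2 | tert-butyl (R)-4-[(S)-4-benzyl-2-oxooxazolidin-3-yl]-3-(3,4-dimethoxybenzyl)-4-oxobutanoate | COc1ccc(C[C@H](CC(=O)OC(C)(C)C)C(=O)N2[C@@H](Cc3ccccc3)COC2=O)cc1OC
F10 | step 2 | tert-butyl (R)-4-(3,4-dimethoxyphenyl)-3-(hydroxymethyl)butanoate | COc1ccc(C[C@H](CC(=O)OC(C)(C)C)CO)cc1OC
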